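**Assumption:** the SMILES is taken at face value, i.e. the (1(10)Z,4S,5S,6S,7S,8R,11R) isomer; carbons are labelled C1–C15 in germacrane numbering (C12 = lactone carbonyl, C13 = methyl on C11, C14 = methyl on C10, C15 = methyl on C4).

## Retrosynthetic overview

1. Both angelates come off last (C11: acylation of the tertiary alkoxide; C6: Mitsunobu esterification with inversion). The ten-membered ring is then opened at the C1=C10 (Z) olefin, which is closed by ring-closing metathesis.
2. The oxirane comes from hydroxyl-directed epoxidation of an (E)-allylic alcohol; the C5–C6 bond comes from chelation-controlled alkenyl addition to a lactone aldehyde.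
3. The γ-lactone (C7, C8, C11, C12) is a menthyloxybutenolide elaborated by 1,4-addition (C6 as a dithiane), hydroxylation then methylation (C11), and indium methallylation (C8–C9).
4. Key step: singlet-oxygen dearomatization of furfural with excision of the formyl carbon. The resulting butenolide is fixed as one acetal epimer with (+)-menthol, and that single centre is the only external stereochemical input, relayed to all six stereocentres.
5. Ring order: lactone, then oxirane, then carbocycle.

## Route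

Step 1
Reactants: 1 furfural
Product: 2 5-hydroxyfuran-2(5H)-one (racemic hemiacylal)
Conditions: O2, visible light, 4,5,6,7-tetrachloro-2',4',5',7'-tetraiodofluorescein disodium salt (rose bengal, cat.), MeOH, 20 °C
Reagents that add atoms: dioxygen (O=O)
Why: Singlet oxygen adds [4+2] across the furan (Schenck photooxygenation), breaking its aromaticity, and methanolysis of the endoperoxide expels the formyl carbon as methyl formate to leave the four-carbon butenolide that becomes C12, C11, C7 and C8.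

Step 2
Reactants: 2 5-hydroxyfuran-2(5H)-one; 3 (+)-menthol
Product: 4 (5S)-5-{[(1S,2R,5S)-5-methyl-2-(propan-2-yl)cyclohexyl]oxy}furan-2(5H)-one
Conditions: 4-toluenesulfonic acid (cat.), toluene, reflux (Dean–Stark); crystallization from petroleum ether, mother liquor re-equilibrated with acid and recrystallized
Reagents that add atoms: none
Why: Acid-catalysed acetalization gives both acetal epimers, which interconvert under acid, and crystallization-induced asymmetric transformation funnels the material to the crystalline (5S) epimer (mirror image of the known (5R)-l-menthyloxy butenolide), so the acetal carbon (future C8) is set by the auxiliary.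

Step 3
Reactants: 4 (5S)-menthyloxybutenolide; 5 1,3-dithiane
Product: 9 (3S,4S,5S)-4-(1,3-dithian-2-yl)-5-{[(1S,2R,5S)-5-methyl-2-(propan-2-yl)cyclohexyl]oxy}-3-[(triethylsilyl)oxy]dihydrofuran-2(3H)-one, via 2-lithio-1,3-dithiane 6 (not isolated), via lithium enolate 7 (not isolated), via lithium alkoxide 8 (not isolated)
Conditions: 5, n-BuLi, THF, −25 °C; add 4, −78 °C; then trans-2-(phenylsulfonyl)-3-phenyloxaziridine (1.05 equiv), −78 °C; then Et3SiCl, imidazole, −78 → 0 °C
Reagents that add atoms: trans-2-(phenylsulfonyl)-3-phenyloxaziridine (O=S(=O)(c1ccccc1)N1OC1c1ccccc1); chlorotriethylsilane (CC[Si](Cl)(CC)CC)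
Why: Michael addition of the dithiane anion occurs only anti to the menthyloxy group (sets C7), the enolate is hydroxylated by the Davis oxaziridine anti to the new dithianyl group (this C11 configuration is provisional and erased in step 4), and the alkoxide is silylated in the same pot.

Step 4
Reactants: 9 silyloxy lactone
Product: 11 (3R,4S,5S)-4-(1,3-dithian-2-yl)-3-methyl-5-{[(1S,2R,5S)-5-methyl-2-(propan-2-yl)cyclohexyl]oxy}-3-[(triethylsilyl)oxy]dihydrofuran-2(3H)-one, via lithium enolate 10 (not isolated)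
Conditions: LiN(i-Pr)2, THF, −78 °C; MeI, −78 → −40 °C
Reagents that add atoms: iodomethane (CI)
Why: Enolate alkylation of the α-silyloxy lactone, with methyl iodide entering anti to the neighbouring dithianyl group, creates the C11 quaternary centre with oxygen cis to the C7 side chain (11R of the target).

Step 5
Reactants: 11 methylated lactone
Product: 12 (3R,4S)-4-(1,3-dithian-2-yl)-3,5-dihydroxy-3-methyldihydrofuran-2(3H)-one (lactol, mixture of C5 anomers)
Conditions: CF3CO2H–H2O–THF (2:1:2), 20 °C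
Reagents that add atoms: water (O)
Why: Acid hydrolysis of the pseudo-ester acetal releases the auxiliary and cleaves the silyl ether while the dithioacetal survives, unmasking C8 as a lactol (aldehyde acid) with C6 still masked.

Step 6
Reactants: 12 lactol
Product: 14 (3R,4R,5R)-4-(1,3-dithian-2-yl)-3-hydroxy-3-methyl-5-(2-methylprop-2-en-1-yl)dihydrofuran-2(3H)-one, via hydroxy acid 13 (not isolated)
Conditions: In powder, 3-bromo-2-methylprop-1-ene, THF–H2O (1:1), 25 °C; then 1 M HCl
Reagents that add atoms: 3-bromo-2-methylprop-1-ene (CC(=C)CBr)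
Why: Aqueous Barbier allylation of the ring-opened aldehyde with the methallylindium reagent occurs on the face anti to the dithianyl-bearing neighbour (the β-hydroxyl chelate and the Felkin–Anh model agree), and acid relactonization gives the 7,8-trans lactone, setting C8 (8R of the target).

Step 7
Reactants: 14 methallyl lactone
Product: 15 (2R,3R,4R)-4-hydroxy-4-methyl-2-(2-methylprop-2-en-1-yl)-5-oxotetrahydrofuran-3-carbaldehyde
Conditions: MeI, CaCO3, MeCN–H2O (9:1), 40 °C; used crude and cold
Reagents that add atoms: water (O)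
Why: Alkylative hydrolysis of the dithioacetal (S-methylation, then hydrolysis) frees the C6 aldehyde under near-neutral conditions that spare the olefin, lactone and tertiary alcohol, with no stereocentre touched.

Step 8
Reactants: 16 hex-1-en-5-yne
Product: 18 (1E)-1-iodo-2-methylhexa-1,5-diene, via alkenylalane 17 (not isolated)
Conditions: AlMe3 (2 equiv), Cp2ZrCl2 (20 mol %), CH2Cl2, 0 → 25 °C; then I2, THF, −30 °C
Reagents that add atoms: trimethylaluminium (C[Al](C)C); iodine (II)
Why: Negishi zirconium-catalysed carboalumination adds methyl and aluminium syn across the alkyne (methyl to the internal carbon), and iodinolysis with retention gives the (E)-iodide that fixes the C4=C5 geometry and carries C15.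

Step 9
Reactants: 15 lactone aldehyde; 18 (1E)-1-iodo-2-methylhexa-1,5-diene
Product: 20 (3R,4R,5R)-3-hydroxy-4-[(1S,2E)-1-hydroxy-3-methylhepta-2,6-dien-1-yl]-3-methyl-5-(2-methylprop-2-en-1-yl)dihydrofuran-2(3H)-one, via alkenyllithium 19 (not isolated)
Conditions: 18, t-BuLi (2 equiv per iodide), Et2O, −78 °C; add (2.5 equiv) to 15 and MgBr2·OEt2 (3 equiv), CH2Cl2, −78 °C; NH4Cl work-up
Reagents that add atoms: none
Why: Chelation-controlled carbonyl addition, in which magnesium bridges the C11 alkoxide and the aldehyde oxygen and the alkenyl group attacks from the side of H-7, gives the (S)-carbinol, i.e. the C6 epimer of the target, which is what step 10 needs and step 11 corrects.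

Step 10
Reactants: 20 allylic alcohol
Product: 21 (3R,4R,5R)-4-{(R)-[(2S,3S)-3-(but-3-en-1-yl)-3-methyloxiran-2-yl](hydroxy)methyl}-3-hydroxy-3-methyl-5-(2-methylprop-2-en-1-yl)dihydrofuran-2(3H)-one
Conditions: 3-chloroperoxybenzoic acid (1.05 equiv), NaHCO3, CH2Cl2, −20 → 0 °C
Reagents that add atoms: 3-chloroperoxybenzoic acid (OOC(=O)c1cccc(Cl)c1)
Why: Henbest hydroxyl-directed epoxidation of the most electron-rich (trisubstituted) olefin proceeds through the A-1,3-minimized conformer (C15 methyl cis to C6), delivering oxygen syn to the hydroxyl (threo) and setting C4 and C5 as 4S,5S.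

Step 11
Reactants: 21 threo epoxy alcohol; 22 angelic acid ((2Z)-2-methylbut-2-enoic acid)
Product: 23 (S)-[(2S,3S)-3-(but-3-en-1-yl)-3-methyloxiran-2-yl][(2R,3S,4R)-4-hydroxy-4-methyl-2-(2-methylprop-2-en-1-yl)-5-oxotetrahydrofuran-3-yl]methyl (2Z)-2-methylbut-2-enoate
Conditions: PPh3, diisopropyl azodicarboxylate, toluene, 0 → 25 °C
Reagents that add atoms: none
Why: Mitsunobu esterification displaces the activated secondary hydroxyl by angelate with clean SN2 inversion, installing the C6 ester and turning the threo array into the erythro 4S,5S,6S array of the target, while the tertiary C11 hydroxyl does not react.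

Step 12
Reactants: 23 seco-diene
Product: 24 (1(10)Z,4S,5S,6S,7S,8R,11R)-6-angeloyloxy-4,5-epoxy-11-hydroxygermacr-1(10)-en-12,8-olide
Conditions: second-generation Grubbs catalyst RuCl2(=CHPh)(H2IMes)(PCy3) (10 mol %), 1,4-benzoquinone (20 mol %), toluene (1 mM), 80 °C
Reagents that add atoms: none
Why: Ring-closing metathesis between the terminal vinyl group (C1) and the methallyl group (C10) releases ethene and closes the carbocycle, and the ten-membered ring together with the trans-fused lactone and trans-oxirane favours the less strained (Z) trisubstituted olefin.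

Step 13
Reactants: 24 macrocyclic hydroxy lactone; 22 angelic acid
Product: 27 target CNP0118683.3, (1(10)Z,4S,5S,6S,7S,8R,11R)-6,11-bis(angeloyloxy)-4,5-epoxygermacr-1(10)-en-12,8-olide, via mixed anhydride 25 (not isolated), via lithium alkoxide 26 (not isolated)
Conditions: 22, 2,4,6-trichlorobenzoyl chloride, Et3N, toluene, 20 °C; separately 24, LiN(SiMe3)2 (1.1 equiv), THF, −78 °C; combine, −78 → −20 °C
Reagents that add atoms: none
Why: Yamaguchi-type acylation of the pre-formed tertiary lithium alkoxide by the angelic mixed anhydride at low temperature esterifies the hindered C11 hydroxyl without Z-to-E isomerization and creates no new stereocentre.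

## Compound list

1 | furfural (furan-2-carbaldehyde) | O=Cc1ccco1 | starting material
2 | 5-hydroxyfuran-2(5H)-one (racemic) | OC1OC(=O)C=C1 | intermediate
3 | (+)-menthol, (1S,2R,5S)-5-methyl-2-(propan-2-yl)cyclohexan-1-ol | O[C@H]1C[C@@H](C)CC[C@@H]1C(C)C | starting material
4 | (5S)-5-[(1S,2R,5S)-menthyloxy]furan-2(5H)-one | C1=CC(=O)O[C@@H]1O[C@H]2C[C@@H](C)CC[C@@H]2C(C)C | intermediate
5 | 1,3-dithiane | C1CSCSC1 | starting material
6 | 2-lithio-1,3-dithiane | [Li]C1SCCCS1 | intermediate (not isolated)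
7 | lithium enolate of the 1,4-adduct (dithianyl trans to menthyloxy) | [Li]OC1=C[C@H](C2SCCCS2)[C@@H](O[C@H]3C[C@@H](C)CC[C@@H]3C(C)C)O1 | intermediate (not isolated)
8 | lithium alkoxide of the (3S,4S,5S)-3-hydroxy lactone | C1CSC(SC1)[C@@H]2[C@@H](O[C@H]3C[C@@H](C)CC[C@@H]3C(C)C)OC(=O)[C@H]2O[Li] | intermediate (not isolated)
9 | (3S,4S,5S)-4-(1,3-dithian-2-yl)-5-[(1S,2R,5S)-menthyloxy]-3-[(triethylsilyl)oxy]dihydrofuran-2(3H)-one | C1CSC(SC1)[C@@H]2[C@@H](O[C@H]3C[C@@H](C)CC[C@@H]3C(C)C)OC(=O)[C@H]2O[Si](CC)(CC)CC | intermediate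
10 | lithium enolate of 9 | [Li]OC1=C(O[Si](CC)(CC)CC)[C@H](C2SCCCS2)[C@@H](O[C@H]3C[C@@H](C)CC[C@@H]3C(C)C)O1 | intermediate (not isolated)
11 | (3R,4S,5S)-4-(1,3-dithian-2-yl)-3-methyl-5-[(1S,2R,5S)-menthyloxy]-3-[(triethylsilyl)oxy]dihydrofuran-2(3H)-one | C1CSC(SC1)[C@@H]2[C@@H](O[C@H]3C[C@@H](C)CC[C@@H]3C(C)C)OC(=O)[C@]2(C)O[Si](CC)(CC)CC | intermediate
12 | (3R,4S)-4-(1,3-dithian-2-yl)-3,5-dihydroxy-3-methyldihydrofuran-2(3H)-one (C5 anomers) | C1CSC(SC1)[C@@H]2C(O)OC(=O)[C@]2(C)O | intermediate
13 | (2R,3R,4R)-3-(1,3-dithian-2-yl)-2,4-dihydroxy-2,6-dimethylhept-6-enoic acid | OC(=O)[C@](C)(O)[C@H](C1SCCCS1)[C@H](O)CC(C)=C | intermediate (not isolated)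
14 | (3R,4R,5R)-4-(1,3-dithian-2-yl)-3-hydroxy-3-methyl-5-(2-methylprop-2-en-1-yl)dihydrofuran-2(3H)-one | C1CSC(SC1)[C@@H]2[C@@H](CC(C)=C)OC(=O)[C@]2(C)O | intermediate
15 | (2R,3R,4R)-4-hydroxy-4-methyl-2-(2-methylprop-2-en-1-yl)-5-oxotetrahydrofuran-3-carbaldehyde | O=C[C@@H]1[C@@H](CC(C)=C)OC(=O)[C@]1(C)O | intermediate
16 | hex-1-en-5-yne | C#CCCC=C | starting material
17 | dimethyl[(1E)-2-methylhexa-1,5-dien-1-yl]alane | C[Al](C)/C=C(\C)CCC=C | intermediate (not isolated)
18 | (1E)-1-iodo-2-methylhexa-1,5-diene | I/C=C(\C)CCC=C | intermediate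
19 | [(1E)-2-methylhexa-1,5-dien-1-yl]lithium | [Li]/C=C(\C)CCC=C | intermediate (not isolated)
20 | (3R,4R,5R)-3-hydroxy-4-[(1S,2E)-1-hydroxy-3-methylhepta-2,6-dien-1-yl]-3-methyl-5-(2-methylprop-2-en-1-yl)dihydrofuran-2(3H)-one | O[C@@H](/C=C(\C)CCC=C)[C@@H]1[C@@H](CC(C)=C)OC(=O)[C@]1(C)O | intermediate
21 | (3R,4R,5R)-4-{(R)-[(2S,3S)-3-(but-3-en-1-yl)-3-methyloxiran-2-yl](hydroxy)methyl}-3-hydroxy-3-methyl-5-(2-methylprop-2-en-1-yl)dihydrofuran-2(3H)-one | O[C@@H]([C@@H]1O[C@@]1(C)CCC=C)[C@@H]2[C@@H](CC(C)=C)OC(=O)[C@]2(C)O | intermediate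
22 | angelic acid, (2Z)-2-methylbut-2-enoic acid | C/C=C(/C)C(=O)O | starting material
23 | (S)-[(2S,3S)-3-(but-3-en-1-yl)-3-methyloxiran-2-yl][(2R,3S,4R)-4-hydroxy-4-methyl-2-(2-methylprop-2-en-1-yl)-5-oxotetrahydrofuran-3-yl]methyl (2Z)-2-methylbut-2-enoate | C/C=C(/C)C(=O)O[C@H]([C@@H]1O[C@@]1(C)CCC=C)[C@@H]2[C@@H](CC(C)=C)OC(=O)[C@]2(C)O | intermediate
24 | (1(10)Z,4S,5S,6S,7S,8R,11R)-6-angeloyloxy-4,5-epoxy-11-hydroxygermacr-1(10)-en-12,8-olide | C/C=C(/C)C(=O)O[C@H]1[C@@H]2[C@@H](C/C(C)=C\CC[C@]3(C)O[C@@H]13)OC(=O)[C@]2(C)O | intermediate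
25 | (2Z)-2-methylbut-2-enoic 2,4,6-trichlorobenzoic anhydride | C/C=C(/C)C(=O)OC(=O)c1c(Cl)cc(Cl)cc1Cl | intermediate (not isolated)
26 | lithium 11-alkoxide of 24 | C/C=C(/C)C(=O)O[C@H]1[C@@H]2[C@@H](C/C(C)=C\CC[C@]3(C)O[C@@H]13)OC(=O)[C@]2(C)O[Li] | intermediate (not isolated)
27 | CNP0118683.3, (1(10)Z,4S,5S,6S,7S,8R,11R)-6,11-bis(angeloyloxy)-4,5-epoxygermacr-1(10)-en-12,8-olide | C/C=C(/C)C(=O)O[C@H]1[C@@H]2[C@@H](C/C(C)=C\CC[C@]3(C)O[C@@H]13)OC(=O)[C@]2(C)OC(=O)/C(C)=C\C | target

## Step count and risks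

Total step count: 13. Longest linear sequence: 12 (steps 1–7 and 9–13; step 8 is a one-step side branch).

Three steps most likely to fail, each with a fallback:

**Step 9 (facial control in the alkenyl addition).** If the chelate does not control the addition, or the β-hydroxy aldehyde suffers retro-aldol cleavage with the basic reagent, the fallback sets out from 15 and 18 and comes back at 20. Couple them under neutral Nozaki–Hiyama–Kishi conditions (CrCl2, 2 mol % NiCl2, DMSO), which gives 20 mixed with its C6 epimer, the (1R)-allylic alcohol F1. Oxidize the mixture with Dess–Martin periodinane to the single (E)-enone F2. Reduce F2 under reagent control with (S)-1-methyl-3,3-diphenyltetrahydro-1H,3H-pyrrolo[1,2-c][1,3,2]oxazaborole (the (S)-Me-CBS catalyst) and catecholborane, the enone olefin acting as the large group, to give 20.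

**Step 11 (Mitsunobu inversion at a hindered carbinol next to an oxirane).** If substitution is too slow or elimination wins, the fallback sets out from 21 and comes back at 23 by inverting C6 through redox instead of displacement. Oxidize 21 with Dess–Martin periodinane to the epoxy ketone F3. Reduce F3 with Zn(BH4)2 in Et2O at −20 °C, where zinc chelates the carbonyl and oxirane oxygens and delivers the erythro (6S) epoxy alcohol F4. Esterify F4 with 22 (2,4,6-trichlorobenzoyl chloride, Et3N, 4-(dimethylamino)pyridine, toluene) to give 23.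

**Step 12 (ring-closing metathesis; the riskiest step).** If oligomers or no closure result on the flexible seco-diene 23, the fallback sets out from 21 and comes back at 24 by closing the ring one stage earlier on a conformationally locked substrate. Bridge the cis-disposed C6 and C11 hydroxyls of 21 with t-Bu2Si(OTf)2 and 2,6-lutidine to give the cyclic silylene F5, which folds the two olefinic arms toward each other. Ring-closing metathesis of F5 with the same ruthenium catalyst gives the macrocyclic silylene F6. Cleave the silylene with n-Bu4NF buffered with acetic acid to give the macrocyclic 6-epi diol F7. Mitsunobu esterification of F7 with 22 (PPh3, diisopropyl azodicarboxylate) inverts C6 and gives 24.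

## Further compounds

F1 | step 9 | (3R,4R,5R)-3-hydroxy-4-[(1R,2E)-1-hydroxy-3-methylhepta-2,6-dien-1-yl]-3-methyl-5-(2-methylprop-2-en-1-yl)dihydrofuran-2(3H)-one (C6 epimer of 20) | O[C@H](/C=C(\C)CCC=C)[C@@H]1[C@@H](CC(C)=C)OC(=O)[C@]1(C)O
F2 | step 9 | (3R,4R,5R)-3-hydroxy-3-methyl-4-[(2E)-3-methylhepta-2,6-dienoyl]-5-(2-methylprop-2-en-1-yl)dihydrofuran-2(3H)-one | O=C(/C=C(\C)CCC=C)[C@@H]1[C@@H](CC(C)=C)OC(=O)[C@]1(C)O
F3 | step 11 | (3R,4R,5R)-4-{[(2R,3S)-3-(but-3-en-1-yl)-3-methyloxiran-2-yl]carbonyl}-3-hydroxy-3-methyl-5-(2-methylprop-2-en-1-yl)dihydrofuran-2(3H)-one | O=C([C@@H]1O[C@@]1(C)CCC=C)[C@@H]2[C@@H](CC(C)=C)OC(=O)[C@]2(C)O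
F4 | step 11 | (3R,4R,5R)-4-{(S)-[(2S,3S)-3-(but-3-en-1-yl)-3-methyloxiran-2-yl](hydroxy)methyl}-3-hydroxy-3-methyl-5-(2-methylprop-2-en-1-yl)dihydrofuran-2(3H)-one (C6 epimer of 21) | O[C@H]([C@@H]1O[C@@]1(C)CCC=C)[C@@H]2[C@@H](CC(C)=C)OC(=O)[C@]2(C)O
F5 | step 12 | cyclic di-tert-butylsilylene of 21 (silicon bridging O6 and O11) | CC(C)(C)[Si]1(C(C)(C)C)O[C@@H]([C@@H]2O[C@@]2(C)CCC=C)[C@@H]3[C@@H](CC(C)=C)OC(=O)[C@]3(C)O1
F6 | step 12 | (1(10)Z,4S,5S,6R,7S,8R,11R)-4,5-epoxy-6,11-[(di-tert-butylsilanediyl)bis(oxy)]germacr-1(10)-en-12,8-olide | CC(C)(C)[Si]1(C(C)(C)C)O[C@@H]2[C@@H]3[C@@H](C/C(C)=C\CC[C@]4(C)O[C@@H]24)OC(=O)[C@]3(C)O1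
F7 | step 12 | (1(10)Z,4S,5S,6R,7R,8R,11R)-4,5-epoxy-6,11-dihydroxygermacr-1(10)-en-12,8-olide | O[C@@H]1[C@@H]2[C@@H](C/C(C)=C\CC[C@]3(C)O[C@@H]13)OC(=O)[C@]2(C)O
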